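## Retrosynthetic overview

1. Target 24 ⇒ desilylation of 23 ⇒ the dienoate C2=C3 bond is made by Horner–Wadsworth–Emmons union of lactone phosphonoacetate 18 with hydroxy enal 22.
2. 18 ⇒ hydroxy δ-lactone 17. Its C4–C5 bond (acid numbering) and both carbinol centres come from a new organocatalytic vinylogous Mukaiyama aldol of aldehyde 8 with γ-alkoxy silyl dienolate 12. The only ring (the δ-lactone) is closed afterwards by 1,4-reduction and lactonisation.
3. 8 ⇒ syn-2,4-dimethyl hemiester 2 from organocatalytic desymmetrisation of meso anhydride 1 (first stereocentres), then Negishi coupling with (E)-2-bromobut-2-ene 5.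
4. 22 ⇒ organocatalytic α-hydroxymethylation of achiral aldehyde 19, trapped in the same flask by Wittig olefination.

Assumption: (DHQD)2AQN is taken to deliver hemiester 2 in the (2R,4S) sense (if the sense is opposite, the pseudoenantiomer (DHQ)2AQN is used), and compounds 9, 10, 19 and 20 are taken as purchasable.

## Route

Step 1
Reactants: 1 (3R,5S)-3,5-dimethyloxane-2,6-dione (meso-2,4-dimethylglutaric anhydride)
Product: 2 (2R,4S)-5-methoxy-2,4-dimethyl-5-oxopentanoic acid
Conditions: (DHQD)2AQN (10 mol%), MeOH (10 equiv), Et2O, −30 °C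
Reagents that add atoms: methanol, CO
Why: Organocatalytic desymmetrising methanolysis of a meso anhydride, in which the quinuclidine nitrogen of the bis-cinchona alkaloid acts as a chiral general base and selects one enantiotopic carbonyl, so both methyl-bearing centres (2R,4S) are fixed at once from an achiral substrate.

Step 2
Reactants: 2 (2R,4S)-5-methoxy-2,4-dimethyl-5-oxopentanoic acid
Product: 3 methyl (2S,4R)-5-hydroxy-2,4-dimethylpentanoate
Conditions: BH3·SMe2 (1.2 equiv), THF, 0 °C → rt; aqueous work-up; used directly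
Reagents that add atoms: none
Why: Chemoselective borane reduction of the carboxylic acid (acyloxyborane pathway) beside the methyl ester, with both stereocentres untouched.

Step 3
Reactants: 3 methyl (2S,4R)-5-hydroxy-2,4-dimethylpentanoate
Product: 4 methyl (2S,4R)-5-iodo-2,4-dimethylpentanoate
Conditions: I2, PPh3, imidazole, CH2Cl2, 0 °C → rt
Reagents that add atoms: iodine, II
Why: Appel-type iodination of the primary alcohol by SN2 displacement at CH2, which involves no stereocentre and outruns lactonisation of the hydroxy ester.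

Step 4
Reactants: 4 methyl (2S,4R)-5-iodo-2,4-dimethylpentanoate; 5 (2E)-2-bromobut-2-ene
Product: 7 methyl (2S,4R,6E)-2,4,6-trimethyloct-6-enoate, via alkylzinc iodide 6 (not isolated)
Conditions: Zn dust (activated with BrCH2CH2Br and Me3SiCl), DMA, 40 °C; then 5 (2 equiv), PdCl2(dppf) (5 mol%), THF/DMA, 45 °C
Reagents that add atoms: none
Why: Zinc insertion into the primary C–I bond gives an ester-tolerant alkylzinc, and Negishi sp3–sp2 cross-coupling then proceeds with retention of the alkene geometry (E in the product), the bidentate dppf ligand suppressing β-hydride elimination.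

Step 5
Reactants: 7 methyl (2S,4R,6E)-2,4,6-trimethyloct-6-enoate
Product: 8 (2S,4R,6E)-2,4,6-trimethyloct-6-enal
Conditions: iBu2AlH (1.1 equiv), CH2Cl2, −78 °C; MeOH, then aqueous Rochelle salt; crude aldehyde used at once
Reagents that add atoms: none
Why: Partial ester reduction stops at the tetrahedral aluminium hemiacetal at −78 °C and releases the aldehyde on work-up, and these non-basic conditions do not epimerise the α-stereocentre.

Step 6
Reactants: 9 2-[(4-methoxyphenyl)methoxy]acetaldehyde; 10 methyl 2-(triphenyl-λ5-phosphanylidene)acetate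
Product: 11 methyl (2E)-4-[(4-methoxyphenyl)methoxy]but-2-enoate
Conditions: CH2Cl2, rt
Reagents that add atoms: none
Why: Wittig olefination with a stabilised ylide gives the E-enoate.

Step 7
Reactants: 11 methyl (2E)-4-[(4-methoxyphenyl)methoxy]but-2-enoate
Product: 12 triethyl({(3Z)-1-methoxy-4-[(4-methoxyphenyl)methoxy]buta-1,3-dien-1-yl}oxy)silane
Conditions: LiN(iPr)2, DMPU, THF, −78 °C; Et3SiCl, −78 °C → rt; filtered and used crude
Reagents that add atoms: chlorotriethylsilane, CC[Si](Cl)(CC)CC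
Why: Kinetic γ-deprotonation of the E-enoate (vinylogous enolisation) followed by O-silylation gives the silyl dienolate, and the cis-directing effect of the γ-alkoxy group favours the 3Z enol ether.

Step 8
Reactants: 8 (2S,4R,6E)-2,4,6-trimethyloct-6-enal; 12 triethyl({(3Z)-1-methoxy-4-[(4-methoxyphenyl)methoxy]buta-1,3-dien-1-yl}oxy)silane
Product: 14 methyl (2E,4R,5R,6S,8R,10E)-5-hydroxy-4-[(4-methoxyphenyl)methoxy]-6,8,10-trimethyldodeca-2,10-dienoate, via triethylsilyl aldol ether 13 (not isolated)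
Conditions: chiral IDPi Brønsted acid (BINOL-derived N-triflyl imidodiphosphorimidate, 2 mol%, enantiomer matched to Felkin attack), 12 (1.5 equiv), toluene, −78 → −60 °C; then 1 M HCl, THF, 0 °C
Reagents that add atoms: none
Why: Proposed new method: the silylated IDPi (a silylium–chiral anion pair formed from the acid and 12) activates the aldehyde, and the γ-carbon of the dienolate, which is the nucleophilic terminus just as in 2-silyloxyfurans where it also carries oxygen, attacks through an open transition state in which the 3Z-alkoxy group gives the 4,5-syn relationship (4R, as in BF3-promoted additions of γ-alkoxyallylstannanes) while Felkin–Anh attack on the Si face, reinforced by the matched confined anion, sets 5R (5,6-syn), with silyl transfer to the aldolate turning the catalyst over; the closest known reaction type is the disulfonimide- or IDPi-catalysed vinylogous Mukaiyama aldol reaction of crotonate-derived silyl dienolates and of 2-silyloxyfurans, which has not been shown for an acyclic γ-alkoxy dienolate with an α-branched aliphatic aldehyde.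

Step 9
Reactants: 14 methyl (2E,4R,5R,6S,8R,10E)-5-hydroxy-4-[(4-methoxyphenyl)methoxy]-6,8,10-trimethyldodeca-2,10-dienoate
Product: 16 (5R,6R)-6-[(2S,4R,6E)-4,6-dimethyloct-6-en-2-yl]-5-[(4-methoxyphenyl)methoxy]oxan-2-one, via saturated hydroxy ester 15 (not isolated)
Conditions: Cu(OAc)2·H2O (5 mol%), 1,2-bis(diphenylphosphino)benzene (5 mol%), (EtO)2MeSiH (2.5 equiv), tBuOH (2 equiv), toluene, rt; then PPTS (10 mol%), toluene, 50 °C
Reagents that add atoms: none
Why: Copper hydride 1,4-reduction touches only the conjugated enoate (the isolated trisubstituted alkene and the PMB ether are inert), and acid-catalysed lactonisation of the δ-hydroxy ester then closes the δ-lactone, since O4 is blocked as its PMB ether and no γ-lactone can form.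

Step 10
Reactants: 16 (5R,6R)-6-[(2S,4R,6E)-4,6-dimethyloct-6-en-2-yl]-5-[(4-methoxyphenyl)methoxy]oxan-2-one
Product: 17 (5R,6R)-6-[(2S,4R,6E)-4,6-dimethyloct-6-en-2-yl]-5-hydroxyoxan-2-one
Conditions: DDQ (1.3 equiv), CH2Cl2/pH 7 phosphate buffer (10:1), 0 °C; used without delay
Reagents that add atoms: none
Why: Oxidative PMB cleavage by DDQ (hydride abstraction to the oxocarbenium ion, then hydrolysis) frees the hydroxyl under buffered neutral conditions that avoid acid- or base-induced translactonisation to the γ-lactone.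

Step 11
Reactants: 17 (5R,6R)-6-[(2S,4R,6E)-4,6-dimethyloct-6-en-2-yl]-5-hydroxyoxan-2-one
Product: 18 (2R,3R)-2-[(2S,4R,6E)-4,6-dimethyloct-6-en-2-yl]-6-oxooxan-3-yl 2-(diethoxyphosphoryl)acetate
Conditions: (EtO)2P(O)CH2CO2H, DCC, CH2Cl2, 0 °C → rt
Reagents that add atoms: diethylphosphonoacetic acid, CCOP(=O)(CC(=O)O)OCC
Why: Carbodiimide (Steglich-type) acylation with the highly reactive phosphonoacetic acid esterifies the hindered secondary alcohol without added base and with retention at the carbinol centre.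

Step 12
Reactants: 19 4-[(tert-butyldimethylsilyl)oxy]butanal; 20 2-(triphenyl-λ5-phosphanylidene)propanal
Product: 22 (2E,4R)-6-[(tert-butyldimethylsilyl)oxy]-4-(hydroxymethyl)-2-methylhex-2-enal, via hydroxymethyl aldehyde 21 (not isolated)
Conditions: aqueous formaldehyde (3 equiv), (R)-α,α-diphenylprolinol trimethylsilyl ether (20 mol%), pH 7 phosphate buffer, toluene, rt; phases separated; then 20, toluene, 40 °C
Reagents that add atoms: formaldehyde, C=O
Why: Enamine-catalysed α-hydroxymethylation in which the (R)-diarylprolinol silyl ether shields one face of the E-enamine so that formaldehyde adds to the other and sets the (S) centre of 21, and Wittig olefination with the stabilised formyl ylide traps this labile β-hydroxy aldehyde as the E-enal (the descriptor becomes 4R by priority change only).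

Step 13
Reactants: 18 (2R,3R)-2-[(2S,4R,6E)-4,6-dimethyloct-6-en-2-yl]-6-oxooxan-3-yl 2-(diethoxyphosphoryl)acetate; 22 (2E,4R)-6-[(tert-butyldimethylsilyl)oxy]-4-(hydroxymethyl)-2-methylhex-2-enal
Product: 23 (2R,3R)-2-[(2S,4R,6E)-4,6-dimethyloct-6-en-2-yl]-6-oxooxan-3-yl (2E,4E,6R)-8-[(tert-butyldimethylsilyl)oxy]-6-(hydroxymethyl)-4-methylocta-2,4-dienoate
Conditions: LiCl, iPr2NEt, MeCN, rt
Reagents that add atoms: none
Why: Masamune–Roush Horner–Wadsworth–Emmons olefination (LiCl-chelated phosphonate, amine base) joins the two halves, forms the 2E alkene and tolerates the free primary hydroxyl and the lactone.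

Step 14
Reactants: 23 (2R,3R)-2-[(2S,4R,6E)-4,6-dimethyloct-6-en-2-yl]-6-oxooxan-3-yl (2E,4E,6R)-8-[(tert-butyldimethylsilyl)oxy]-6-(hydroxymethyl)-4-methylocta-2,4-dienoate
Product: 24 (2R,3R)-2-[(2S,4R,6E)-4,6-dimethyloct-6-en-2-yl]-6-oxooxan-3-yl (2E,4E,6R)-8-hydroxy-6-(hydroxymethyl)-4-methylocta-2,4-dienoate
Conditions: HF·pyridine, pyridine, THF, 0 °C → rt
Reagents that add atoms: none
Why: Fluoride-driven desilylation (Si–F bond formation) removes the primary silyl ether under buffered conditions that leave the lactone, the dienoate ester and both alkenes intact.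

## Compound list

1 | (3R,5S)-3,5-dimethyloxane-2,6-dione (meso-2,4-dimethylglutaric anhydride) | C[C@H]1C[C@@H](C)C(=O)OC1=O | starting material
2 | (2R,4S)-5-methoxy-2,4-dimethyl-5-oxopentanoic acid | OC(=O)[C@H](C)C[C@H](C)C(=O)OC | intermediate
3 | methyl (2S,4R)-5-hydroxy-2,4-dimethylpentanoate | OC[C@H](C)C[C@H](C)C(=O)OC | intermediate
4 | methyl (2S,4R)-5-iodo-2,4-dimethylpentanoate | IC[C@H](C)C[C@H](C)C(=O)OC | intermediate
5 | (2E)-2-bromobut-2-ene | C/C=C(\C)Br | starting material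
6 | [(2R,4S)-5-methoxy-2,4-dimethyl-5-oxopentyl]zinc iodide | I[Zn]C[C@H](C)C[C@H](C)C(=O)OC | intermediate (not isolated)
7 | methyl (2S,4R,6E)-2,4,6-trimethyloct-6-enoate | C/C=C(\C)C[C@H](C)C[C@H](C)C(=O)OC | intermediate
8 | (2S,4R,6E)-2,4,6-trimethyloct-6-enal | C/C=C(\C)C[C@H](C)C[C@H](C)C=O | intermediate
9 | 2-[(4-methoxyphenyl)methoxy]acetaldehyde | O=CCOCc1ccc(OC)cc1 | starting material
10 | methyl 2-(triphenyl-λ5-phosphanylidene)acetate | COC(=O)C=P(c1ccccc1)(c1ccccc1)c1ccccc1 | starting material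
11 | methyl (2E)-4-[(4-methoxyphenyl)methoxy]but-2-enoate | COC(=O)/C=C/COCc1ccc(OC)cc1 | intermediate
12 | triethyl({(3Z)-1-methoxy-4-[(4-methoxyphenyl)methoxy]buta-1,3-dien-1-yl}oxy)silane (C1=C2 geometry not defined) | COC(O[Si](CC)(CC)CC)=C/C=C\OCc1ccc(OC)cc1 | intermediate
13 | methyl (2E,4R,5R,6S,8R,10E)-4-[(4-methoxyphenyl)methoxy]-6,8,10-trimethyl-5-[(triethylsilyl)oxy]dodeca-2,10-dienoate | C/C=C(\C)C[C@H](C)C[C@H](C)[C@@H](O[Si](CC)(CC)CC)[C@H](OCc1ccc(OC)cc1)/C=C/C(=O)OC | intermediate (not isolated)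
14 | methyl (2E,4R,5R,6S,8R,10E)-5-hydroxy-4-[(4-methoxyphenyl)methoxy]-6,8,10-trimethyldodeca-2,10-dienoate | C/C=C(\C)C[C@H](C)C[C@H](C)[C@@H](O)[C@H](OCc1ccc(OC)cc1)/C=C/C(=O)OC | intermediate
15 | methyl (4R,5R,6S,8R,10E)-5-hydroxy-4-[(4-methoxyphenyl)methoxy]-6,8,10-trimethyldodec-10-enoate | C/C=C(\C)C[C@H](C)C[C@H](C)[C@@H](O)[C@H](OCc1ccc(OC)cc1)CCC(=O)OC | intermediate (not isolated)
16 | (5R,6R)-6-[(2S,4R,6E)-4,6-dimethyloct-6-en-2-yl]-5-[(4-methoxyphenyl)methoxy]oxan-2-one | C/C=C(\C)C[C@H](C)C[C@H](C)[C@H]1OC(=O)CC[C@H]1OCc1ccc(OC)cc1 | intermediate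
17 | (5R,6R)-6-[(2S,4R,6E)-4,6-dimethyloct-6-en-2-yl]-5-hydroxyoxan-2-one | C/C=C(\C)C[C@H](C)C[C@H](C)[C@H]1OC(=O)CC[C@H]1O | intermediate
18 | (2R,3R)-2-[(2S,4R,6E)-4,6-dimethyloct-6-en-2-yl]-6-oxooxan-3-yl 2-(diethoxyphosphoryl)acetate | C/C=C(\C)C[C@H](C)C[C@H](C)[C@H]1OC(=O)CC[C@H]1OC(=O)CP(=O)(OCC)OCC | intermediate
19 | 4-[(tert-butyldimethylsilyl)oxy]butanal | O=CCCCO[Si](C)(C)C(C)(C)C | starting material
20 | 2-(triphenyl-λ5-phosphanylidene)propanal | CC(C=O)=P(c1ccccc1)(c1ccccc1)c1ccccc1 | starting material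
21 | (2S)-4-[(tert-butyldimethylsilyl)oxy]-2-(hydroxymethyl)butanal | O=C[C@H](CO)CCO[Si](C)(C)C(C)(C)C | intermediate (not isolated)
22 | (2E,4R)-6-[(tert-butyldimethylsilyl)oxy]-4-(hydroxymethyl)-2-methylhex-2-enal | O=C/C(C)=C/[C@H](CO)CCO[Si](C)(C)C(C)(C)C | intermediate
23 | (2R,3R)-2-[(2S,4R,6E)-4,6-dimethyloct-6-en-2-yl]-6-oxooxan-3-yl (2E,4E,6R)-8-[(tert-butyldimethylsilyl)oxy]-6-(hydroxymethyl)-4-methylocta-2,4-dienoate | C/C=C(\C)C[C@H](C)C[C@H](C)[C@H]1OC(=O)CC[C@H]1OC(=O)/C=C/C(C)=C/[C@H](CO)CCO[Si](C)(C)C(C)(C)C | intermediate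
24 | (2R,3R)-2-[(2S,4R,6E)-4,6-dimethyloct-6-en-2-yl]-6-oxooxan-3-yl (2E,4E,6R)-8-hydroxy-6-(hydroxymethyl)-4-methylocta-2,4-dienoate | C/C=C(\C)C[C@H](C)C[C@H](C)[C@H]1OC(=O)CC[C@H]1OC(=O)/C=C/C(C)=C/[C@H](CO)CCO | target

## Summary

Total step count: 14.
Longest linear sequence: 11 steps (steps 1–5, 8–11, 13 and 14).

The three steps most likely to fail:

Step 8 (proposed new method). The risks are α- instead of γ-attack of the dienolate, low 4,5-syn selectivity, and a Prins-type reaction of the trisubstituted alkene with the activated aldehyde. The fallback uses known chemistry, sets out from aldehyde 8 and comes back at hydroxy lactone 17 (steps 6, 7, 9 and 10 then fall away). BF3·OEt2-promoted addition (CH2Cl2, −78 °C) of the γ-silyloxyallylstannane tert-butyldimethyl{[(1Z)-3-(tributylstannyl)prop-1-en-1-yl]oxy}silane F1 (made from allyl tert-butyldimethylsilyl ether with sBuLi, then Bu3SnCl) passes through an open, Felkin-controlled transition state. It gives the syn,syn alcohol (3R,4R,5S,7R,9E)-3-[(tert-butyldimethylsilyl)oxy]-5,7,9-trimethylundeca-1,9-dien-4-ol F2. Acryloyl chloride and iPr2NEt convert it into (3R,4R,5S,7R,9E)-3-[(tert-butyldimethylsilyl)oxy]-5,7,9-trimethylundeca-1,9-dien-4-yl prop-2-enoate F3. Ring-closing metathesis with second-generation Grubbs catalyst RuCl2(H2IMes)(PCy3)(=CHPh) closes (5R,6R)-5-[(tert-butyldimethylsilyl)oxy]-6-[(2S,4R,6E)-4,6-dimethyloct-6-en-2-yl]-5,6-dihydro-2H-pyran-2-one F4. Copper hydride 1,4-reduction (the conditions of step 9 without the acid stage) gives (5R,6R)-5-[(tert-butyldimethylsilyl)oxy]-6-[(2S,4R,6E)-4,6-dimethyloct-6-en-2-yl]oxan-2-one F5, and HF·pyridine then frees 17.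

Step 12. The β-hydroxy aldehyde 21 can dehydrate or racemise before the sluggish formyl ylide has reacted. The fallback sets out from aldehyde 19 and comes back at hydroxy enal 22. Intermediate 21 is generated as in step 12 but trapped at rt with the more reactive ester ylide ethyl 2-(triphenyl-λ5-phosphanylidene)propanoate, which gives ethyl (2E,4R)-6-[(tert-butyldimethylsilyl)oxy]-4-(hydroxymethyl)-2-methylhex-2-enoate F6. Reduction with iBu2AlH gives the diol (2E,4R)-6-[(tert-butyldimethylsilyl)oxy]-4-(hydroxymethyl)-2-methylhex-2-en-1-ol F7, and MnO2 oxidises only its allylic hydroxyl to give 22.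

Step 13. The α-methyl enal is a weak electrophile, and the free hydroxyl and the lactone may suffer under prolonged exposure to base. The fallback sets out from hydroxy enal 22 and hydroxy lactone 17 (step 11 is then left out) and comes back at target 24. TBSCl and imidazole convert 22 into (2E,4R)-6-[(tert-butyldimethylsilyl)oxy]-4-{[(tert-butyldimethylsilyl)oxy]methyl}-2-methylhex-2-enal F8. Horner–Wadsworth–Emmons olefination with the dianion of diethylphosphonoacetic acid (nBuLi, THF) gives (2E,4E,6R)-8-[(tert-butyldimethylsilyl)oxy]-6-{[(tert-butyldimethylsilyl)oxy]methyl}-4-methylocta-2,4-dienoic acid F9. Steglich esterification (DCC, DMAP, CH2Cl2) with 17 gives (2R,3R)-2-[(2S,4R,6E)-4,6-dimethyloct-6-en-2-yl]-6-oxooxan-3-yl (2E,4E,6R)-8-[(tert-butyldimethylsilyl)oxy]-6-{[(tert-butyldimethylsilyl)oxy]methyl}-4-methylocta-2,4-dienoate F10, and HF·pyridine gives 24.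

## Further compounds

F1 | step 8 | tert-butyldimethyl{[(1Z)-3-(tributylstannyl)prop-1-en-1-yl]oxy}silane | CCCC[Sn](CCCC)(CCCC)C/C=C\O[Si](C)(C)C(C)(C)C
F2 | step 8 | (3R,4R,5S,7R,9E)-3-[(tert-butyldimethylsilyl)oxy]-5,7,9-trimethylundeca-1,9-dien-4-ol | C/C=C(\C)C[C@H](C)C[C@H](C)[C@@H](O)[C@H](O[Si](C)(C)C(C)(C)C)C=C
F3 | step 8 | (3R,4R,5S,7R,9E)-3-[(tert-butyldimethylsilyl)oxy]-5,7,9-trimethylundeca-1,9-dien-4-yl prop-2-enoate | C/C=C(\C)C[C@H](C)C[C@H](C)[C@@H](OC(=O)C=C)[C@H](O[Si](C)(C)C(C)(C)C)C=C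
F4 | step 8 | (5R,6R)-5-[(tert-butyldimethylsilyl)oxy]-6-[(2S,4R,6E)-4,6-dimethyloct-6-en-2-yl]-5,6-dihydro-2H-pyran-2-one | C/C=C(\C)C[C@H](C)C[C@H](C)[C@H]1OC(=O)C=C[C@H]1O[Si](C)(C)C(C)(C)C
F5 | step 8 | (5R,6R)-5-[(tert-butyldimethylsilyl)oxy]-6-[(2S,4R,6E)-4,6-dimethyloct-6-en-2-yl]oxan-2-one | C/C=C(\C)C[C@H](C)C[C@H](C)[C@H]1OC(=O)CC[C@H]1O[Si](C)(C)C(C)(C)C
F6 | step 12 | ethyl (2E,4R)-6-[(tert-butyldimethylsilyl)oxy]-4-(hydroxymethyl)-2-methylhex-2-enoate | CCOC(=O)/C(C)=C/[C@H](CO)CCO[Si](C)(C)C(C)(C)C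
F7 | step 12 | (2E,4R)-6-[(tert-butyldimethylsilyl)oxy]-4-(hydroxymethyl)-2-methylhex-2-en-1-ol | OC/C(C)=C/[C@H](CO)CCO[Si](C)(C)C(C)(C)C
F8 | step 13 | (2E,4R)-6-[(tert-butyldimethylsilyl)oxy]-4-{[(tert-butyldimethylsilyl)oxy]methyl}-2-methylhex-2-enal | O=C/C(C)=C/[C@H](CO[Si](C)(C)C(C)(C)C)CCO[Si](C)(C)C(C)(C)C
F9 | step 13 | (2E,4E,6R)-8-[(tert-butyldimethylsilyl)oxy]-6-{[(tert-butyldimethylsilyl)oxy]methyl}-4-methylocta-2,4-dienoic acid | OC(=O)/C=C/C(C)=C/[C@H](CO[Si](C)(C)C(C)(C)C)CCO[Si](C)(C)C(C)(C)C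
F10 | step 13 | (2R,3R)-2-[(2S,4R,6E)-4,6-dimethyloct-6-en-2-yl]-6-oxooxan-3-yl (2E,4E,6R)-8-[(tert-butyldimethylsilyl)oxy]-6-{[(tert-butyldimethylsilyl)oxy]methyl}-4-methylocta-2,4-dienoate | C/C=C(\C)C[C@H](C)C[C@H](C)[C@H]1OC(=O)CC[C@H]1OC(=O)/C=C/C(C)=C/[C@H](CO[Si](C)(C)C(C)(C)C)CCO[Si](C)(C)C(C)(C)C
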